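**Plan**

- Retrosynthesis: the ring B C3–CH2 (prenyl) bond is cut first by a retro-[3,3] shift, leading back to the ring B 4-O-(1,1-dimethylallyl) ether of the unprenylated benzil. The ether O–C(CH3)2 bond is cut next, then the two aryl–C(=O) bonds of the dione.
- Forward: two MOM-protected aryl bromides are lithiated and added one after the other to 1,4-dimethylpiperazine-2,3-dione, which supplies both carbonyl carbons. Acid deprotection then gives the triol benzil.
- The ring B C4–OH is alkylated with 3-chloro-3-methylbut-1-yne, the alkyne is semihydrogenated, and heating moves the five-carbon unit from O4 to C3.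
- Enabling feature: the ring B C4–OH is the only hydroxyl not hydrogen-bonded to a carbonyl, so it can be etherified without protecting groups. C3 lies between it and the chelated C2–OH, and that chelate gives the C3–C4 bond the double-bond character needed for the shift.
- No ring is formed. The target is achiral and its only olefin carries two identical methyl groups, so no stereochemistry has to be set.

Key step: step 7

Remark: 2-hydroxybenzils can equilibrate with cyclic 2-hydroxybenzofuran-3-one hemiketals; the open, doubly chelated dione form reported for the natural product is assumed for all free-phenol intermediates.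

**Step 1**
Reactants: 1 4-bromoresorcinol (4-bromobenzene-1,3-diol)
Product: 2 1-bromo-2,4-bis(methoxymethoxy)benzene
Conditions: NaH (2.5 equiv), DMF, 0 °C; MOMCl (2.5 equiv), 0 °C to rt
Reagents that add atoms: chloromethyl methyl ether (MOMCl), COCCl
Why: Williamson-type O-alkylation of both sodium phenoxides with the reactive α-chloro ether should give the bis-acetal, which is stable to organolithiums and is removed later by aqueous acid.

**Step 2**
Reactants: 3 2-bromo-5-methoxyphenol
Product: 4 1-bromo-4-methoxy-2-(methoxymethoxy)benzene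
Conditions: NaH (1.3 equiv), DMF, 0 °C; MOMCl (1.3 equiv), 0 °C to rt
Reagents that add atoms: chloromethyl methyl ether (MOMCl), COCCl
Why: The same Williamson-type MOM protection masks the only acidic proton of the ring A fragment before bromine–lithium exchange.

**Step 3**
Reactants: 2 1-bromo-2,4-bis(methoxymethoxy)benzene; 5 1,4-dimethylpiperazine-2,3-dione; 4 1-bromo-4-methoxy-2-(methoxymethoxy)benzene
Product: 10 1-[2,4-bis(methoxymethoxy)phenyl]-2-[4-methoxy-2-(methoxymethoxy)phenyl]ethane-1,2-dione, via ring B aryllithium 6 (not isolated), via mono-adduct lithium alkoxide 7 (not isolated), via ring A aryllithium 8 (not isolated), via bis-adduct dilithium dialkoxide 9 (not isolated)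
Conditions: 2, n-BuLi (1.0 equiv), THF, −78 °C; cannulate into 5 (1.0 equiv), THF, −78 °C, 1 h; add aryllithium from 4 and n-BuLi (1.2 equiv, THF, −78 °C); −78 °C to 0 °C; 1 M HCl, 0 °C, brief
Reagents that add atoms: none
Why: This is a sequential double acyl substitution on a cyclic oxalic diamide after bromine–lithium exchange, in which the first aryllithium gives a chelated tetrahedral lithium hemiaminal that does not collapse in the cold, so the second, different aryllithium adds to the remaining amide carbonyl and cold dilute acid releases the unsymmetrical diaryl 1,2-dione with the MOM ethers intact.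

**Step 4**
Reactants: 10 1-[2,4-bis(methoxymethoxy)phenyl]-2-[4-methoxy-2-(methoxymethoxy)phenyl]ethane-1,2-dione
Product: 11 1-(2,4-dihydroxyphenyl)-2-(2-hydroxy-4-methoxyphenyl)ethane-1,2-dione
Conditions: 3 M HCl (aq)/THF 1:2, 50 °C
Reagents that add atoms: none
Why: Acid-catalysed hydrolysis of the three aryl methoxymethyl acetals should free the triol, with water rather than an alcohol as nucleophile so that no mixed ketal forms at the dione and the aryl methyl ether is untouched.

**Step 5**
Reactants: 11 1-(2,4-dihydroxyphenyl)-2-(2-hydroxy-4-methoxyphenyl)ethane-1,2-dione; 12 3-chloro-3-methylbut-1-yne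
Product: 13 1-[2-hydroxy-4-(2-methylbut-3-yn-2-yloxy)phenyl]-2-(2-hydroxy-4-methoxyphenyl)ethane-1,2-dione
Conditions: 12 (1.5 equiv), K2CO3 (1.2 equiv), KI (0.2 equiv), CuI (0.1 equiv), DMF, 60 °C
Reagents that add atoms: none
Why: Copper-assisted Williamson-type propargylation of a phenol with a tertiary propargylic chloride should be chemoselective, because only the ring B C4–OH (para to a carbonyl, not hydrogen-bonded) is deprotonated and nucleophilic under carbonate conditions, as is general for 2,4-dihydroxyaryl ketones.

**Step 6**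
Reactants: 13 1-[2-hydroxy-4-(2-methylbut-3-yn-2-yloxy)phenyl]-2-(2-hydroxy-4-methoxyphenyl)ethane-1,2-dione
Product: 14 1-[2-hydroxy-4-(2-methylbut-3-en-2-yloxy)phenyl]-2-(2-hydroxy-4-methoxyphenyl)ethane-1,2-dione
Conditions: H2 (1 atm), 5% Pd/CaCO3 poisoned with Pb(OAc)2, quinoline, EtOAc, rt, stopped after 1 equiv of H2
Reagents that add atoms: none
Why: Lindlar-type semihydrogenation of the terminal alkyne over lead-poisoned palladium should stop at the vinyl group and leave the chelated aryl ketones and the tertiary allylic C–O bond intact.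

**Step 7**
Reactants: 14 1-[2-hydroxy-4-(2-methylbut-3-en-2-yloxy)phenyl]-2-(2-hydroxy-4-methoxyphenyl)ethane-1,2-dione
Product: 16 licoagrodione, via cyclohexadienone 15 (not isolated)
Conditions: PhNEt2 (degassed), 135 °C, Ar
Reagents that add atoms: none
Why: Aromatic Claisen rearrangement: the O–C4=C3 unit of ring B and the 1,1-dimethylallyl group form an allyl vinyl ether that should undergo a concerted chair-like [3,3] shift, breaking the tertiary C–O bond while the terminal CH2 bonds to ring B C3, so that allylic transposition delivers a normal 3-methylbut-2-enyl group, and enolisation of dienone 15 then restores the aromatic ring with a free C4–OH. The closest known reaction type is the thermal rearrangement of 4-O-(1,1-dimethylallyl) ethers of 2,4-dihydroxyaryl ketones to their 3-prenyl derivatives. No ring is closed and no stereocentre remains, since the sp3 carbon of 15 is lost on tautomerisation. The step needs migration to C3 and not to C5: the resonance-assisted hydrogen bond between the C2–OH and the C1 carbonyl favours the Kekulé form with a C1=C2 bond and therefore C3=C4 double-bond character, which steers the allyl terminus to the carbon between the two oxygens. The gem-dimethyl substitution at the breaking C–O bond lowers the barrier so that moderate heating should suffice for the dione, and the weakly basic amine solvent should suppress acid-catalysed loss of the allyl group and chroman formation.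

**Compound list**

1 | 4-bromoresorcinol (4-bromobenzene-1,3-diol) | Oc1ccc(Br)c(O)c1 | starting material
2 | 1-bromo-2,4-bis(methoxymethoxy)benzene | COCOc1ccc(Br)c(OCOC)c1 | intermediate
3 | 2-bromo-5-methoxyphenol | COc1ccc(Br)c(O)c1 | starting material
4 | 1-bromo-4-methoxy-2-(methoxymethoxy)benzene | COCOc1cc(OC)ccc1Br | intermediate
5 | 1,4-dimethylpiperazine-2,3-dione | CN1CCN(C)C(=O)C1=O | starting material
6 | 2,4-bis(methoxymethoxy)phenyllithium | [Li]c1ccc(OCOC)cc1OCOC | intermediate (not isolated)
7 | lithium 2-[2,4-bis(methoxymethoxy)phenyl]-1,4-dimethyl-3-oxopiperazin-2-olate (racemic) | [Li]OC1(c2ccc(OCOC)cc2OCOC)N(C)CCN(C)C1=O | intermediate (not isolated)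
8 | 4-methoxy-2-(methoxymethoxy)phenyllithium | [Li]c1ccc(OC)cc1OCOC | intermediate (not isolated)
9 | dilithium 2-[2,4-bis(methoxymethoxy)phenyl]-3-[4-methoxy-2-(methoxymethoxy)phenyl]-1,4-dimethylpiperazine-2,3-diolate (diastereomer mixture) | [Li]OC1(c2ccc(OCOC)cc2OCOC)N(C)CCN(C)C1(O[Li])c1ccc(OC)cc1OCOC | intermediate (not isolated)
10 | 1-[2,4-bis(methoxymethoxy)phenyl]-2-[4-methoxy-2-(methoxymethoxy)phenyl]ethane-1,2-dione | COCOc1ccc(C(=O)C(=O)c2ccc(OC)cc2OCOC)c(OCOC)c1 | intermediate
11 | 1-(2,4-dihydroxyphenyl)-2-(2-hydroxy-4-methoxyphenyl)ethane-1,2-dione | COc1ccc(C(=O)C(=O)c2ccc(O)cc2O)c(O)c1 | intermediate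
12 | 3-chloro-3-methylbut-1-yne | C#CC(C)(C)Cl | starting material
13 | 1-[2-hydroxy-4-(2-methylbut-3-yn-2-yloxy)phenyl]-2-(2-hydroxy-4-methoxyphenyl)ethane-1,2-dione | COc1ccc(C(=O)C(=O)c2ccc(OC(C)(C)C#C)cc2O)c(O)c1 | intermediate
14 | 1-[2-hydroxy-4-(2-methylbut-3-en-2-yloxy)phenyl]-2-(2-hydroxy-4-methoxyphenyl)ethane-1,2-dione | COc1ccc(C(=O)C(=O)c2ccc(OC(C)(C)C=C)cc2O)c(O)c1 | intermediate
15 | 1-[2-hydroxy-3-(3-methylbut-2-enyl)-4-oxocyclohexa-1,5-dien-1-yl]-2-(2-hydroxy-4-methoxyphenyl)ethane-1,2-dione (racemic, transient) | COc1ccc(C(=O)C(=O)C2=C(O)C(CC=C(C)C)C(=O)C=C2)c(O)c1 | intermediate (not isolated)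
16 | licoagrodione, 1-[2,4-dihydroxy-3-(3-methylbut-2-enyl)phenyl]-2-(2-hydroxy-4-methoxyphenyl)ethane-1,2-dione | COc1ccc(C(=O)C(=O)c2ccc(O)c(CC=C(C)C)c2O)c(O)c1 | target

**Step count**

Total steps: 7. Longest linear sequence: 6 steps (1 → 2 → 10 → 11 → 13 → 14 → 16; the branch from 3 is equally long).

**Steps most likely to fail**

Step 7. The tertiary C–O bond may ionise and shed the five-carbon unit as isoprene, part of the migration may go to ring B C5, or the freed C4–OH may add to the new olefin to give a chroman. The fallback forms the C3–CH2 bond by directed metalation instead; it sets out from 2 and returns at 16. Bromide 2 is deprotonated at the CH between its two acetal oxygens with LDA (THF, −78 °C) to give 3-bromo-2,6-bis(methoxymethoxy)phenyllithium F1. CuI (10 mol %) and prenyl bromide (1-bromo-3-methylbut-2-ene) should then give 1-bromo-2,4-bis(methoxymethoxy)-3-(3-methylbut-2-enyl)benzene F2. As in step 3, n-BuLi converts F2 into 2,4-bis(methoxymethoxy)-3-(3-methylbut-2-enyl)phenyllithium F3, which adds to 5 to give lithium 2-[2,4-bis(methoxymethoxy)-3-(3-methylbut-2-enyl)phenyl]-1,4-dimethyl-3-oxopiperazin-2-olate F4. Aryllithium 8 then gives dilithium 2-[2,4-bis(methoxymethoxy)-3-(3-methylbut-2-enyl)phenyl]-3-[4-methoxy-2-(methoxymethoxy)phenyl]-1,4-dimethylpiperazine-2,3-diolate F5, and cold dilute HCl releases 1-[2,4-bis(methoxymethoxy)-3-(3-methylbut-2-enyl)phenyl]-2-[4-methoxy-2-(methoxymethoxy)phenyl]ethane-1,2-dione F6. Hydrolysis of the three acetals (3 M HCl, THF, rt to 40 °C, kept short to spare the prenyl olefin) should give 16.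

Step 3. The two aryllithium additions may scramble to symmetrical diones, the second addition to the hindered hemiaminal alkoxide may stall, or proton transfer may isomerise an aryllithium. The fallback builds the dione by alkyne oxidation; it sets out from 4 and returns at 10. Sonogashira coupling of 4 with ethynyltrimethylsilane (PdCl2(PPh3)2, CuI, Et3N, 80 °C) should give trimethyl{[4-methoxy-2-(methoxymethoxy)phenyl]ethynyl}silane F7. K2CO3 in MeOH frees 1-ethynyl-4-methoxy-2-(methoxymethoxy)benzene F8, and a second Sonogashira coupling with 2 gives 1-{[2,4-bis(methoxymethoxy)phenyl]ethynyl}-4-methoxy-2-(methoxymethoxy)benzene F9. Oxidation of the diarylalkyne with KMnO4 (NaHCO3, MgSO4, acetone/water, rt) should give 10.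

Step 5. Substitution at the tertiary chloride may be slow and lose out to elimination to the enyne, and a chelated hydroxyl may be alkylated in part. The fallback installs the 1,1-dimethylallyl ether directly; it sets out from 11 and returns at 14, bypassing 13 and step 6. Tsuji–Trost O-allylation of 11 with tert-butyl 2-methylbut-3-en-2-yl carbonate and Pd(PPh3)4 (5 mol %) in THF at 0 °C should deliver the branched aryl ether at the most acidic, non-chelated C4–OH. It makes no new compound.

**Further compounds**

F1 | step 7 | 3-bromo-2,6-bis(methoxymethoxy)phenyllithium | [Li]c1c(OCOC)ccc(Br)c1OCOC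
F2 | step 7 | 1-bromo-2,4-bis(methoxymethoxy)-3-(3-methylbut-2-enyl)benzene | COCOc1ccc(Br)c(OCOC)c1CC=C(C)C
F3 | step 7 | 2,4-bis(methoxymethoxy)-3-(3-methylbut-2-enyl)phenyllithium | [Li]c1ccc(OCOC)c(CC=C(C)C)c1OCOC
F4 | step 7 | lithium 2-[2,4-bis(methoxymethoxy)-3-(3-methylbut-2-enyl)phenyl]-1,4-dimethyl-3-oxopiperazin-2-olate | [Li]OC1(c2ccc(OCOC)c(CC=C(C)C)c2OCOC)N(C)CCN(C)C1=O
F5 | step 7 | dilithium 2-[2,4-bis(methoxymethoxy)-3-(3-methylbut-2-enyl)phenyl]-3-[4-methoxy-2-(methoxymethoxy)phenyl]-1,4-dimethylpiperazine-2,3-diolate | [Li]OC1(c2ccc(OCOC)c(CC=C(C)C)c2OCOC)N(C)CCN(C)C1(O[Li])c1ccc(OC)cc1OCOC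
F6 | step 7 | 1-[2,4-bis(methoxymethoxy)-3-(3-methylbut-2-enyl)phenyl]-2-[4-methoxy-2-(methoxymethoxy)phenyl]ethane-1,2-dione | COCOc1ccc(C(=O)C(=O)c2ccc(OC)cc2OCOC)c(OCOC)c1CC=C(C)C
F7 | step 3 | trimethyl{[4-methoxy-2-(methoxymethoxy)phenyl]ethynyl}silane | COCOc1cc(OC)ccc1C#C[Si](C)(C)C
F8 | step 3 | 1-ethynyl-4-methoxy-2-(methoxymethoxy)benzene | COCOc1cc(OC)ccc1C#C
F9 | step 3 | 1-{[2,4-bis(methoxymethoxy)phenyl]ethynyl}-4-methoxy-2-(methoxymethoxy)benzene | COCOc1ccc(C#Cc2ccc(OC)cc2OCOC)c(OCOC)c1
F0 | step 5 | none | none
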